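Count what the partner does before you count equivalents.

solid substrate 20 mM; solid reagent 36.0 mM; time 10 d

    solid reagent ⇌ partner, rate k1*(cs1 - [partner]) while solid is left; crystals form when [partner] > cs1 (cs1 = 8.3 mM, k1 = 3.0 × 10⁻⁴ min⁻¹)
    dissolved substrate + partner → target (k2 = 5.2 M⁻¹ min⁻¹)
    solid substrate ⇌ dissolved substrate, rate k3*(cs3 - [dissolved substrate]) while solid is left; crystals form when [dissolved substrate] > cs3 (cs3 = 9.8 mM, k3 = 5.2 × 10⁻⁴ min⁻¹)
    solid substrate + target → side product B (k4 = 0.0015 M⁻¹ min⁻¹)
    solid product ⇌ target, rate k5*(cs5 - [target]) while solid is left; crystals form when [target] > cs5 (cs5 = 2.6 mM, k5 = 0.081 min⁻¹)
    partner → side product A (k6 = 0.11 min⁻¹)

- percent here means solid substrate units held: one side product B counts as two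
- what is said of target includes solid product
- solid substrate, solid product, solid reagent is a solid; its amount is given per volume of the solution
- at the start none of the solid reagent is in solution
- at the start none of the solid substrate is in solution
- dissolved substrate means what is dissolved; the solid is not counted in it
- run time (flask): 10 d

- target and solid product together at 10 d, in percent of the solid substrate charged
- concentration of dissolved substrate in solution at 25 h, in percent of saturation
- the change that raises the amount of target and solid product together at 10 d, in percent of the solid substrate charged most ("none" if none brings more than 2 percentage points) (amber / teal / red / grey / none)
- amount of target and solid product together at 10 d, in percent of the solid substrate charged, after red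

- amber: doubling the solubility in step 3, all else as stated
- teal: doubling the dissolution coefficient of step 5, all else as stated
- red: doubling the dissolution coefficient of step 1, all else as stated
- grey: doubling the dissolution coefficient of step 3, all else as stated

Two chemists argue over this flask. The first counts equivalents: solid reagent stands at 1.80 equivalents to solid substrate, and step 1 can deliver up to 179% of the substrate charge by 10 d into a solution kept empty. So solid substrate is the limiting reagent, and she writes down 100 percent.

The second chemist, and I side with him, follows the partner once it is dissolved. It either meets dissolved substrate in step 2 or decays to side product A. The two paths take equal shares when c(dissolved substrate) equals the step 6 constant over the step 2 constant, 21.2 mM, the even-split level. At any other c, the share reaching target (the selectivity) is c over c plus that level.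

A saturated solution holds 9.8 mM, less than the even-split level, so even then the share is 31.7%. My own reckoning puts that share on the whole 36.0 mM of solid reagent, which gives 57.0% of the substrate charge, for a solution kept saturated.

The forecast, from the second chemist's side, stands lower than my figure: 44.2% for y, 50.8% for sat, amber as best, 36.5% after red. Its ground is that the partner feed “mostly decays to side product A”.

The simulation gives 44.5%, 50.8%, amber as best with a gain of 17 percentage points, and 37.0% after red, so the forecast held.

In this flask at 5.00 d, partner goes to side product A 2.5 times as fast as into target. At that moment c(dissolved substrate) reads 8.31 mM, below the even-split level, which makes the share 28.2%. The first chemist's count has its region: with step 2 sped up, this flask gives 98.3%.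

A neighbour flask, charged with 22 mM of solid reagent, still holds 1.10 equiv of it to solid substrate. The saturated share of that charge gives 34.8% of the solid substrate for a solution kept saturated, and the computed neighbour stands at 24.8%.

All constants were chosen freely.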